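**Retrosynthetic overview**
1. Target 15 comes from phenol 10 by late-stage editing: ortho-formylation, O-sulfation, dehydration of the C8 tertiary alcohol to the 7,8-alkene, and deallylation.
2. Key disconnection C9–C11: blue-light decarboxylative coupling of the C9 radical from hydroxy acid 4 with o-quinone methide 9 (released from acetate 8). This step forms the bond and sets C9 (arylmethyl α, H β).
3. Acid 4 comes from (+)-sclareolide 1 by excising C12 (enaminone, ozonolysis, alkaline H2O2). Acetate 8 comes from 2,4,5-trihydroxybenzaldehyde 5 (allylation, reduction, acetylation).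
4. No ring is built: rings A and B (with C5, C10 and the temporary C8 control element) are bought in 1, and the benzene ring in 5.

Assumption: the target is taken as the free aryl hydrogen sulfate as drawn; by my reading of the SMILES its C9–H is β (cis to the C10 methyl, i.e. 9-epi relative to drimenol), and drimane numbering is used throughout.

**Route**

Step 1
Reactants: 1 (+)-sclareolide
Product: 2 (E)-11-(dimethylaminomethylidene)sclareolide
Conditions: t-BuOCH(NMe2)2 (2 equiv), toluene, 110 °C, 16 h
Reagents that add atoms: tert-butoxybis(dimethylamino)methane (Bredereck's reagent), CC(C)(C)OC(N(C)C)N(C)C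
Why: Bredereck aminomethylenation: the aminal ester condenses with the lactone α-methylene (C11) to give the push–pull enaminone, driven by loss of tert-butanol and dimethylamine, and no stereocentre is touched.

Step 2
Reactants: 2 (E)-11-(dimethylaminomethylidene)sclareolide
Product: 4 8α-hydroxydriman-11-oic acid, via 11-oxosclareolide 3 (not isolated)
Conditions: O3, CH2Cl2/MeOH, −78 °C; Me2S; then 30% H2O2, NaOH, THF/H2O, 0 °C to rt; HCl to pH 3
Reagents that add atoms: ozone, [O-][O+]=O; hydrogen peroxide, OO
Why: Ozonolysis of the electron-rich enamine C=C gives α-keto lactone 3, and alkaline hydrogen peroxide then opens the lactone and excises C12 as carbonate (oxidative decarboxylation of an α-keto acid), leaving CO2H on C9 and the unbroken C8–O bond as the 8α-alcohol; any epimerisation at C9 is harmless because step 6 erases that centre.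

Step 3
Reactants: 5 2,4,5-trihydroxybenzaldehyde
Product: 6 4,5-bis(allyloxy)-2-hydroxybenzaldehyde
Conditions: allyl bromide (2.1 equiv), K2CO3 (2.1 equiv), DMF, 0 °C to rt
Reagents that add atoms: allyl bromide, C=CCBr
Why: Williamson etherification: the 2-OH chelated to the aldehyde gives the least nucleophilic phenoxide, so two equivalents of allyl bromide cap O4 and O5 and leave it free.

Step 4
Reactants: 6 4,5-bis(allyloxy)-2-hydroxybenzaldehyde
Product: 7 4,5-bis(allyloxy)-2-(hydroxymethyl)phenol
Conditions: NaBH4 (1 equiv), THF/MeOH, 0 °C; aq NH4Cl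
Reagents that add atoms: none
Why: Borohydride reduction of the aryl aldehyde to the salicyl alcohol, with a neutral work-up because the electron-rich benzylic alcohol is acid-sensitive.

Step 5
Reactants: 7 4,5-bis(allyloxy)-2-(hydroxymethyl)phenol
Product: 8 [4,5-bis(allyloxy)-2-hydroxyphenyl]methyl acetate
Conditions: AcCl (1.05 equiv), 2,4,6-collidine (2 equiv), CH2Cl2, −78 °C
Reagents that add atoms: acetyl chloride, CC(Cl)=O
Why: Chemoselective O-acylation: with the non-deprotonating base collidine at low temperature the primary benzylic alcohol is acetylated much faster than the un-ionised phenol, giving a storable o-quinone methide precursor.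

Step 6
Reactants: 4 8α-hydroxydriman-11-oic acid; 8 [4,5-bis(allyloxy)-2-hydroxyphenyl]methyl acetate
Product: 10 11-[4,5-bis(allyloxy)-2-hydroxyphenyl]-9βH-driman-8α-ol, via o-quinone methide 9 (not isolated)
Conditions: Ir[dF(CF3)ppy]2(dtbbpy)PF6 (2 mol%), Cs2CO3 (3 equiv), 8 (2 equiv, added over 6 h), degassed DMSO, 450 nm LEDs, 25 °C; aq NH4Cl
Reagents that add atoms: none
Why: Proposed new method: Cs2CO3 unmasks o-quinone methide 9 from 8 by E1cB loss of acetate while the excited trivalent iridium photocatalyst oxidises the cesium carboxylate of 4; loss of CO2 gives the secondary C9 radical, whose β face is walled off by the syn-axial methyl groups on C8 and C10, so it attacks the unsubstituted methide carbon of 9 through its α face (new C9–C11 bond axial, C9–H β), re-aromatisation drives the addition and divalent iridium reduces the phenoxyl radical to the phenoxide, closing a redox-neutral cycle; the closest known reaction type is the photoredox decarboxylative Giese addition, in particular 1,6-additions of alkyl radicals to isolable δ-aryl p-quinone methides, which to my knowledge has not been shown for a transient methide-unsubstituted o-quinone methide or for a hindered neopentyl-type terpenoid radical under substrate stereocontrol.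

Step 7
Reactants: 10 11-[4,5-bis(allyloxy)-2-hydroxyphenyl]-9βH-driman-8α-ol
Product: 11 2,3-bis(allyloxy)-6-hydroxy-5-(8α-hydroxy-9βH-driman-11-yl)benzaldehyde
Conditions: MgCl2 (3 equiv), Et3N (6 equiv), (CH2O)n (8 equiv), THF, reflux; cold aq citric acid
Reagents that add atoms: paraformaldehyde (as formaldehyde), C=O
Why: Magnesium-mediated ortho-formylation (Casnati–Skattebøl): the magnesium phenoxide delivers formaldehyde only to an ortho carbon, and the single free ortho position lies between the OH and the 4-allyloxy group, which is exactly the aldehyde position of the target.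

Step 8
Reactants: 11 2,3-bis(allyloxy)-6-hydroxy-5-(8α-hydroxy-9βH-driman-11-yl)benzaldehyde
Product: 12 sodium 3,4-bis(allyloxy)-2-formyl-6-(8α-hydroxy-9βH-driman-11-yl)phenyl sulfate
Conditions: SO3·pyridine (3 equiv), pyridine, 40 °C; then aq NaHCO3
Reagents that add atoms: sulfur trioxide–pyridine complex, [O-]S(=O)(=O)[n+]1ccccc1; sodium hydrogen carbonate, [Na+].OC([O-])=O
Why: O-sulfation of a phenol with SO3·pyridine: the only free phenol is the one liberated by the quinone methide coupling (the catechol is masked as allyl ethers) and the hindered tertiary alcohol does not compete at this temperature.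

Step 9
Reactants: 12 sodium 3,4-bis(allyloxy)-2-formyl-6-(8α-hydroxy-9βH-driman-11-yl)phenyl sulfate
Product: 13 sodium 3,4-bis(allyloxy)-2-formyl-6-(9βH-drim-7-en-11-yl)phenyl sulfate
Conditions: MeO2CN(−)SO2N(+)Et3 (Burgess reagent, 2.5 equiv), THF/MeCN, 50 °C
Reagents that add atoms: none
Why: Burgess dehydration: the sulfamoylated tertiary 8α-alcohol eliminates by a syn-Ei/tight-ion-pair pathway that can only take a cis β-hydrogen (H7α or a methyl hydrogen), whereas the C9–H is trans to the leaving group and lies in the nodal plane of any developing C8 cation, so C9 is not touched and the Zaitsev 7,8-alkene should predominate; the formylated, sulfated arene is too deactivated to trap the cation.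

Step 10
Reactants: 13 sodium 3,4-bis(allyloxy)-2-formyl-6-(9βH-drim-7-en-11-yl)phenyl sulfate
Product: 15 2-formyl-3,4-dihydroxy-6-(9βH-drim-7-en-11-yl)phenyl hydrogen sulfate, via sodium sulfate salt 14 (not isolated)
Conditions: Pd(PPh3)4 (5 mol%), TolSO2Na (2.5 equiv), degassed THF/MeOH, rt, Ar; evaporate; then H2O, 1 M HCl to pH 1, 0 °C, n-BuOH extraction
Reagents that add atoms: none
Why: Tsuji–Trost deallylation: zerovalent palladium ionises the two aryl allyl ethers to π-allyl complexes that are captured by sulfinate, conditions that leave the aryl sulfate, aldehyde and trisubstituted alkene alone, and brief cold acidification then protonates the sulfate without affecting any stereocentre.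

**Compound list**
1 | (+)-sclareolide (5S,8R,9R,10S; 8α-O lactone, 9αH) | C[C@@]12CC[C@H]3C(C)(C)CCC[C@]3(C)[C@H]1CC(=O)O2 | starting material
2 | (E)-11-(dimethylaminomethylidene)sclareolide | C[C@@]12CC[C@H]3C(C)(C)CCC[C@]3(C)[C@H]1/C(=C\N(C)C)C(=O)O2 | intermediate
3 | 11-oxosclareolide (α-keto lactone) | C[C@@]12CC[C@H]3C(C)(C)CCC[C@]3(C)[C@H]1C(=O)C(=O)O2 | intermediate (not isolated)
4 | 8α-hydroxydriman-11-oic acid (5S,8R,9R,10S) | C[C@@]1(O)CC[C@H]2C(C)(C)CCC[C@]2(C)[C@H]1C(O)=O | intermediate
5 | 2,4,5-trihydroxybenzaldehyde | O=Cc1cc(O)c(O)cc1O | starting material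
6 | 4,5-bis(allyloxy)-2-hydroxybenzaldehyde | O=Cc1cc(OCC=C)c(OCC=C)cc1O | intermediate
7 | 4,5-bis(allyloxy)-2-(hydroxymethyl)phenol | OCc1cc(OCC=C)c(OCC=C)cc1O | intermediate
8 | [4,5-bis(allyloxy)-2-hydroxyphenyl]methyl acetate | CC(=O)OCc1cc(OCC=C)c(OCC=C)cc1O | intermediate
9 | 4,5-bis(allyloxy)-6-methylidenecyclohexa-2,4-dien-1-one (o-quinone methide) | C=C1C=C(OCC=C)C(OCC=C)=CC1=O | intermediate (not isolated)
10 | 11-[4,5-bis(allyloxy)-2-hydroxyphenyl]-9βH-driman-8α-ol (5S,8R,9S,10S; arylmethyl on C9α) | C[C@@]1(O)CC[C@H]2C(C)(C)CCC[C@]2(C)[C@@H]1Cc1cc(OCC=C)c(OCC=C)cc1O | intermediate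
11 | 2,3-bis(allyloxy)-6-hydroxy-5-(8α-hydroxy-9βH-driman-11-yl)benzaldehyde | C[C@@]1(O)CC[C@H]2C(C)(C)CCC[C@]2(C)[C@@H]1Cc1cc(OCC=C)c(OCC=C)c(C=O)c1O | intermediate
12 | sodium 3,4-bis(allyloxy)-2-formyl-6-(8α-hydroxy-9βH-driman-11-yl)phenyl sulfate | C[C@@]1(O)CC[C@H]2C(C)(C)CCC[C@]2(C)[C@@H]1Cc1cc(OCC=C)c(OCC=C)c(C=O)c1OS(=O)(=O)[O-].[Na+] | intermediate
13 | sodium 3,4-bis(allyloxy)-2-formyl-6-(9βH-drim-7-en-11-yl)phenyl sulfate (5S,9R,10S) | CC1=CC[C@H]2C(C)(C)CCC[C@]2(C)[C@@H]1Cc1cc(OCC=C)c(OCC=C)c(C=O)c1OS(=O)(=O)[O-].[Na+] | intermediate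
14 | sodium 2-formyl-3,4-dihydroxy-6-(9βH-drim-7-en-11-yl)phenyl sulfate | CC1=CC[C@H]2C(C)(C)CCC[C@]2(C)[C@@H]1Cc1cc(O)c(O)c(C=O)c1OS(=O)(=O)[O-].[Na+] | intermediate (not isolated)
15 | 2-formyl-3,4-dihydroxy-6-(9βH-drim-7-en-11-yl)phenyl hydrogen sulfate (5S,9R,10S) | CC1=CC[C@H]2C(C)(C)CCC[C@]2(C)[C@@H]1Cc1cc(O)c(O)c(C=O)c1OS(=O)(=O)O | target

**Step count**
Total: 10 steps. Longest linear sequence: 8 steps (5 → 6 → 7 → 8 → 10 → 11 → 12 → 13 → 15).

**Three steps most likely to fail**

Step 6 (the proposed new coupling). The transient quinone methide may oligomerise or be consumed by phenoxide before the low-concentration radical reaches it, and the electron-rich phenoxides compete for the excited photocatalyst. The fallback uses known chemistry, sets out from 4 and comes back at 10. Acid 4 is converted with N-hydroxyphthalimide and N,N'-diisopropylcarbodiimide into the N-(acyloxy)phthalimide of 8α-hydroxydriman-11-oic acid F4. A thiazolium-derived N-heterocyclic carbene (Cs2CO3 cat., DMSO, 60 °C) then couples F4 with aldehyde 6 by the known decarboxylative radical acylation of aldehydes. The C9 radical is intercepted on its α face by the persistent carbene-bound ketyl radical, giving [4,5-bis(allyloxy)-2-hydroxyphenyl] (8α-hydroxy-9βH-11-nordriman-9-yl) ketone F5. Ethyl chloroformate/Et3N followed by NaBH4 then carries out the known carbonate-triggered deoxygenation of o-acylphenols, through the aryl ethyl carbonate of the ketone F6 and the C11-substituted o-quinone methide F7, to 10.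

Step 9 (regiochemistry of the dehydration: 7,8-alkene versus exocyclic 8(12)-alkene). The fallback sets out from 12 and comes back at 13 and deliberately goes through the other alkene. Ph2S[OC(CF3)2Ph]2 (Martin sulfurane, CH2Cl2, 0 °C) effects anti-elimination from the equatorial 8α-oxygen, which can only use a methyl hydrogen, giving sodium 3,4-bis(allyloxy)-2-formyl-6-(9βH-drim-8(12)-en-11-yl)phenyl sulfate F8. Catalytic anhydrous TsOH in CH2Cl2 at 0 °C then protonates only the 1,1-disubstituted alkene and the C8 cation loses the stereoelectronically aligned H7α (the C9–H is orthogonal), isomerising F8 to 13.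

Step 2 (one-carbon excision; the enaminone of step 1 may form sluggishly on the hindered lactone and the ozonolysis/peroxide sequence has two stages). The fallback is the classical degradation, sets out from 1 and comes back at 4. Enolate oxygenation (KN(SiMe3)2, THF, −78 °C; O2, P(OEt)3) gives 11-hydroxysclareolide F1. LiAlH4 reduces it to 8α,11,12-trihydroxyhomodrimane F2. NaIO4 cleaves the 11,12-diol to 8α-hydroxydriman-11-al F3, and NaClO2/NaH2PO4/2-methyl-2-butene (Pinnick oxidation) gives 4.

Further compounds
F1 | step 2 | 11-hydroxysclareolide (C11 configuration not defined) | C[C@@]12CC[C@H]3C(C)(C)CCC[C@]3(C)[C@H]1C(O)C(=O)O2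
F2 | step 2 | 8α,11,12-trihydroxyhomodrimane (C11 configuration not defined) | C[C@@]1(O)CC[C@H]2C(C)(C)CCC[C@]2(C)[C@H]1C(O)CO
F3 | step 2 | 8α-hydroxydriman-11-al | C[C@@]1(O)CC[C@H]2C(C)(C)CCC[C@]2(C)[C@H]1C=O
F4 | step 6 | N-(acyloxy)phthalimide of 8α-hydroxydriman-11-oic acid | C[C@@]1(O)CC[C@H]2C(C)(C)CCC[C@]2(C)[C@H]1C(=O)ON1C(=O)c2ccccc2C1=O
F5 | step 6 | [4,5-bis(allyloxy)-2-hydroxyphenyl] (8α-hydroxy-9βH-11-nordriman-9-yl) ketone | C[C@@]1(O)CC[C@H]2C(C)(C)CCC[C@]2(C)[C@@H]1C(=O)c1cc(OCC=C)c(OCC=C)cc1O
F6 | step 6 | aryl ethyl carbonate of ketone F5 | C[C@@]1(O)CC[C@H]2C(C)(C)CCC[C@]2(C)[C@@H]1C(=O)c1cc(OCC=C)c(OCC=C)cc1OC(=O)OCC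
F7 | step 6 | C11-substituted o-quinone methide (alkene geometry not defined) | C[C@@]1(O)CC[C@H]2C(C)(C)CCC[C@]2(C)[C@@H]1C=C1C=C(OCC=C)C(OCC=C)=CC1=O
F8 | step 9 | sodium 3,4-bis(allyloxy)-2-formyl-6-(9βH-drim-8(12)-en-11-yl)phenyl sulfate | C=C1CC[C@H]2C(C)(C)CCC[C@]2(C)[C@@H]1Cc1cc(OCC=C)c(OCC=C)c(C=O)c1OS(=O)(=O)[O-].[Na+]
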